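- The product to watch is mono adduct. The first addition (substrate + partner) makes it and the second (partner + mono adduct) eats it, so partner cancels from the ratio of the two rates.

- alpha: substrate 0.010 M (fed, over 5.0 min); partner 0.0150 M; time 10 min; the fed solution adds 1.0 times the starting volume
- beta: substrate 0.010 M (fed, over 5.0 min); partner 0.0150 M; time 5.0 min; the fed solution adds 1.0 times the starting volume

    partner + double product → tris adduct + by-product (k1 = 9.4 M⁻¹ min⁻¹)
    partner + mono adduct → double product + by-product (k2 = 22 M⁻¹ min⁻¹)
    substrate + partner → mono adduct + by-product (k3 = 230 M⁻¹ min⁻¹)
    2 substrate → homo dimer (k4 = 16 M⁻¹ min⁻¹)
    crystals ⇌ by-product, rate k5*(cs5 - [by-product]) while solid is left; crystals form when [by-product] > cs5 (cs5 = 1.8 mM, k5 = 3.0 min⁻¹)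

- in percentages every species weighs as the substrate in it: one homo dimer counts as two
- for by-product the crystals are counted in
- for a step with 2 of a species take k times the square, and two of it per event
- charges are per starting volume, the dose included; the dosed solution carries all of it
- as a solid, counted per litre of solution: crystals
- run time (alpha): 10 min

- which of these there is most of at the end, counted by the substrate in it, alpha (mono adduct / tris adduct / double product / substrate)
- which of these there is most of at the end, counted by the substrate in it, beta (mono adduct / tris adduct / double product / substrate)
- amount of the one of these that there is most of at the end, in percent of the substrate charged, alpha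
- amount of the one of these that there is most of at the end, in percent of the substrate charged, beta

- That ratio is S[substrate]/[mono adduct], where S = 230 M⁻¹ min⁻¹ over 22 M⁻¹ min⁻¹ = 10.5, the selectivity factor. Mono adduct gains in amount while the ratio stands above one and loses below it.
- For a quick number I take one partner used per substrate fed, which after dilution puts partner at 0.00250 M at the end of the feed, and I hold it at that figure throughout. This is my assumption: what the second addition takes stands in for what unreacted substrate has not yet taken.
- Substrate is then pseudo-first-order, and its first-order constant times the feed time is 2.88. A steady feed against that loss leaves, by this reckoning, 32.8% of the charge as substrate.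
- I ignore homo dimer and hold [mono adduct]/[substrate] steady through the feed. The charge that has left substrate, over S times what remains, is 0.196, and mono adduct is that charge divided by one plus this figure.
- So beta, stopped at 5.0 min, gives 56.2% and its leader is mono adduct.
- Alpha runs on to 10 min. I add the leftover substrate to mono adduct and let the sum decay by the second addition at the same partner, which keeps 76.0%. That gives 67.6%, and alpha's leader is mono adduct.
- Your hunch, the forecast, has the same leader in both flasks, mono adduct, but other figures than mine: 64% for alpha and 58% for beta, in its words “mono adduct dominates at both end times”.
- The simulation gives mono adduct at 64.8% in alpha and mono adduct at 58.6% in beta, with substrate in beta at 21.6% against my 32.8%.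
- At 10.0 min alpha has S[substrate]/[mono adduct] at 0.497, partner going by the first addition at 0.50 of its rate by the second, whereas beta at 5.00 min stands at 3.86; beta's mono adduct is still gaining, and alpha's is losing on its way to 52.3% at 100 min. In the neighbour with 0.0025 M of substrate, otherwise as alpha, the same quantity is 0.00539 at 10.0 min, and double product leads with 46.8% against 39.7% of mono adduct.

(All constants stand for no real mixture; the rest is arithmetic.)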